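I start with an easy step: I work with the fraction left and not the fraction made. If 90.0% of the electrophile has reacted, 10.0% of it is left, and 0.288 M each of acid set free and product has formed.

electrophile 0.32 M; solid base 0.0960 M; time 20 s

- the concentration of nucleophile at which the part of the electrophile that has reacted at 20 s is just 90%, in M

    electrophile + nucleophile ⇌ acid set free + product (K1 = 1.1, k1 = 5.7 /M/s)
    acid set free + free base ⇌ salt of the base, settled at all times (K2 = 5.0 /M)
    solid base ⇌ free base, rate k3*(cs3 - [free base]) while solid is left; crystals form when [free base] > cs3 (cs3 = 0.26 M, k3 = 0.039 /s)
    nucleophile + acid set free ⇌ protonated nucleophile, settled at all times (K4 = 240 /M)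

At balance, the main step then permits one thing, the allowed ratio, [acid set free]/[nucleophile], equal to its equilibrium constant times the fraction left over the fraction reacted: 0.122.

With the main step by itself, all the acid stays free, so the free nucleophile must be 2.36 M and the charge 2.65 M.

Next I add protonation. Now [protonated nucleophile] = 240 /M × [acid set free][nucleophile]. I first put the acid set free into that form, which brings [nucleophile] down to 0.0991 M and [acid set free] to 0.0121 M, so nearly all of it does stand there in my reckoning. The charge drops to 0.675 M.

Last I add the base. Its charge of 0.0960 M is below the solubility 0.26 M, and if I take the free base as staying in solution, it enters in about 11.8 s, sooner than 20 s. At that free acid it holds 0.00548 M as salt, which leaves 0.270 M protonated. The remaining electrophile turns over in about 1.77 s, shorter than 20 s, so I treat the flask as balanced and commit to 0.654 M.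

The forecast gives 0.655 M, close to mine, on the ground that “the nucleophile scavenges most of it”.

The simulation gives 0.655 M of nucleophile at the start, and that amount of nucleophile over the electrophile charged is 2.05. In this flask the main step ran early, with 87.0% of the electrophile used at 2.00 s and 99.9% of its turnover behind it at 10.0 s. Meanwhile the solid base was still dissolving, with 20% of that turnover done at 2.00 s and half by 5.21 s. In the flask with twice the electrophile and all other amounts as they are, 52.3% has reacted at the end of the run, so the same rule, taken at balance, gives an allowed ratio of 1.00 there, against 0.122 here.

The numbers of this flask were drawn at random within sensible limits; no experiment stands behind them.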